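Everything rests on unfolding resorcinol ring A into an open poly-β-carbonyl chain. The feature exploited is the substitution pattern of ring A: hydroxyls on a1 and a3, the biaryl bond to d5 of phenol ring D on a4, and, on the adjacent a5, methylene C7 that leads to methine C8 on d6, which is what a 1,3,5-tricarbonyl chain leaves behind when it folds. One base-mediated operation forms a4–a5 by Claisen acylation and a5–a6 by aldol condensation, closing the dihydrophenanthrene carbocycle and aromatic ring A without touching C8 or C9. The precursor is an enantiopure cis-disubstituted dibenzosuberane pentamethyl ether with a methyl acetate arm on C8 and a 2,4-dioxopentyl chain on d5.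

Key step: step 14

**Atom labels**
- Ring A (resorcinol): a1 (C–OH), a2 (CH), a3 (C–OH), a4 (bonded to d5), a5 (bears C7), a6 (CH).
- Ring B (fused catechol): b1 on C8, b3 and b4 oxygenated, b6 on C9.
- Ring C: the pendant 3,4-dioxygenated phenyl on C9.
- Ring D (central phenol): d1 on C10, d3 oxygenated, d5 on a4, d6 on C8.
- The seven-membered ring is C8–b1–b6–C9–C10–d1–d6.
- Reading the target SMILES gives C8 = R and C9 = S. H8 and H9 lie on the same face, so the C7 arm and ring C are cis.

**Design remarks**
- Ring D enters as a symmetric 3,5-dimethoxyphenyl group, so the seven-ring acylation has only one outcome. The d5 oxygen is singled out afterwards through chelation to the C8 ketone.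
- The alkene to be hydrogenated asymmetrically is made geometrically pure from an enol sulfonate.
- Reductive N–O cleavage of an isoxazole stops at the enaminone, so a hydrolysis is built into step 13.
- Both alkene hydrogenations come before the isoxazole arrives, because its N–O bond does not survive H2 over Pd.

**Assumption:** the sense of induction in step 5 is taken from the quadrant picture for trisubstituted alkenes. The ligand antipode written is exchanged for its mirror image if the first run shows the opposite sense.

## Route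

Step 1
Reactants: 1 3',4'-dimethoxyacetophenone; 2 1-bromo-3,5-dimethoxybenzene
Product: 3 1-(3,4-dimethoxyphenyl)-2-(3,5-dimethoxyphenyl)ethan-1-one (carbonyl carbon = C9; CH2 = C10)
Conditions: Pd2(dba)3 (1 mol %), Xantphos (2.5 mol %), NaOtBu (1.3 equiv), THF, 70 °C
Reagents that add atoms: none
Why: Palladium-catalysed α-arylation of an aryl methyl ketone enolate (Buchwald–Hartwig type) stops at monoarylation because the product enolate is more stabilised and more hindered, and it avoids a Friedel–Crafts route in which the very nucleophilic 3,5-dimethoxyphenyl ring would acylate itself.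

Step 2
Reactants: 3 deoxybenzoin
Product: 4 (Z)-1-(3,4-dimethoxyphenyl)-2-(3,5-dimethoxyphenyl)ethenyl 4-methylbenzenesulfonate
Conditions: KN(SiMe3)2 (1.1 equiv), THF, −78 °C; then Ts2O (1.2 equiv), −78 → 0 °C
Reagents that add atoms: p-toluenesulfonic anhydride, Cc1ccc(cc1)S(=O)(=O)OS(=O)(=O)c1ccc(C)cc1
Why: Deoxybenzoins enolise to the Z(O)-enolate with the two aryl groups anti, and O-sulfonylation freezes that geometry; the tosylate is preferred to the triflate because an α-(3,4-dimethoxyphenyl)vinyl triflate would ionise easily and lose its geometry.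

Step 3
Reactants: 5 methyl 2-bromo-4,5-dimethoxybenzoate
Product: 6 methyl 4,5-dimethoxy-2-(4,4,5,5-tetramethyl-1,3,2-dioxaborolan-2-yl)benzoate
Conditions: B2pin2 (1.1 equiv), PdCl2(dppf) (3 mol %), KOAc (3 equiv), 1,4-dioxane, 90 °C
Reagents that add atoms: bis(pinacolato)diboron, CC1(C)OB(OC1(C)C)B1OC(C)(C)C(C)(C)O1
Why: Miyaura borylation of an aryl bromide tolerates the ortho ester, and the weak base KOAc prevents homocoupling.

Step 4
Reactants: 4 enol tosylate; 6 aryl boronate
Product: 7 methyl 2-[(Z)-1-(3,4-dimethoxyphenyl)-2-(3,5-dimethoxyphenyl)ethenyl]-4,5-dimethoxybenzoate (ring B cis to ring D)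
Conditions: Pd(OAc)2 (3 mol %), XPhos (6 mol %), K3PO4 (3 equiv), THF–H2O, 65 °C
Reagents that add atoms: none
Why: Suzuki–Miyaura coupling of an enol tosylate runs with retention, since oxidative addition to zerovalent palladium and reductive elimination both keep the alkene geometry, so ring B takes the place of the tosylate cis to ring D.

Step 5
Reactants: 7 (Z)-triarylethylene
Product: 8 methyl 2-[(1S)-1-(3,4-dimethoxyphenyl)-2-(3,5-dimethoxyphenyl)ethyl]-4,5-dimethoxybenzoate
Conditions: [Ir(cod)((R)-tBu-PHOX)]BArF (2 mol %), H2 (80 bar), CH2Cl2, 25 °C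
Reagents that add atoms: none
Why: Iridium–N,P-catalysed asymmetric hydrogenation of non-chelating trisubstituted (including triaryl) alkenes picks the enantioface by placing the lone vinylic hydrogen in the crowded quadrant of the catalyst, so the pure Z geometry and the ligand configuration together set C9 as S.

Step 6
Reactants: 8 ester
Product: 9 2-[(1S)-1-(3,4-dimethoxyphenyl)-2-(3,5-dimethoxyphenyl)ethyl]-4,5-dimethoxybenzoic acid
Conditions: LiOH·H2O (5 equiv), THF–MeOH–H2O, 60 °C; then 1 M HCl
Reagents that add atoms: lithium hydroxide, [Li+].[OH-]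
Why: Saponification of the benzoate; C9–H has no acidifying neighbour at this stage and is not touched.

Step 7
Reactants: 9 acid
Product: 11 (11S)-11-(3,4-dimethoxyphenyl)-2,3,6,8-tetramethoxy-10,11-dihydro-5H-dibenzo[a,d][7]annulen-5-one (dibenzosuberone; ketone = C8; OMe on b3 b4 d3 d5), via mixed trifluoroacetic anhydride 10 (not isolated)
Conditions: (CF3CO)2O (1.5 equiv), CH2Cl2, 0 → 25 °C
Reagents that add atoms: none
Why: Intramolecular Friedel–Crafts acylation through the acyl trifluoroacetate, a mild electrophile that attacks only the doubly activated ring D position (ortho and para to methoxy, the two candidate sites being equivalent by symmetry) and so should outrun the six-ring closure onto the singly activated ring C.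

Step 8
Reactants: 11 hexamethoxy ketone
Product: 12 (11S)-11-(3,4-dimethoxyphenyl)-6-hydroxy-2,3,8-trimethoxy-10,11-dihydro-5H-dibenzo[a,d][7]annulen-5-one (free OH on d5)
Conditions: BCl3 (1.2 equiv), CH2Cl2, −78 → 0 °C; then H2O
Reagents that add atoms: none
Why: Chelation-controlled ether cleavage, in which BCl3 binds the C8 carbonyl and only the d5 methoxy group can complete a six-membered boron chelate, so chloride removes that methyl group and the five remote ethers remain.

Step 9
Reactants: 12 ortho-hydroxy ketone
Product: 13 (11S)-11-(3,4-dimethoxyphenyl)-2,3,8-trimethoxy-5-oxo-10,11-dihydro-5H-dibenzo[a,d][7]annulen-6-yl trifluoromethanesulfonate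
Conditions: Tf2O (1.2 equiv), pyridine (3 equiv), CH2Cl2, 0 °C
Reagents that add atoms: trifluoromethanesulfonic anhydride, O=S(=O)(OS(=O)(=O)C(F)(F)F)C(F)(F)F
Why: O-sulfonylation of the only free phenol installs the cross-coupling handle at d5 under conditions too weakly basic to disturb C9.

Step 10
Reactants: 13 keto triflate
Product: 15 methyl (2E)-2-[(11S)-11-(3,4-dimethoxyphenyl)-2,3,8-trimethoxy-6-(trifluoromethylsulfonyloxy)-10,11-dihydro-5H-dibenzo[a,d][7]annulen-5-ylidene]acetate (expected major alkene isomer; either isomer serves), via β-hydroxy ester 14 (not isolated)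
Conditions: BrZnCH2CO2Me (3 equiv, preformed from BrCH2CO2Me and Zn dust in THF), THF, 45 °C; 1 M HCl work-up; crude 14, SOCl2 (1.5 equiv), pyridine, CH2Cl2, 0 °C
Reagents that add atoms: methyl bromoacetate, COC(=O)CBr
Why: Reformatsky addition uses a small, non-basic zinc enolate that reaches the hindered diaryl ketone (made more electrophilic by the ortho triflate) without deprotonating the vinylogously acidified C9–H or attacking the sulfonate, and chlorosulfite elimination in pyridine then removes the tertiary doubly benzylic alcohol toward C7, the only neighbouring carbon that bears hydrogen.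

Step 11
Reactants: 15 ylidene acetate
Product: 16 methyl 2-[(5R,11S)-11-(3,4-dimethoxyphenyl)-2,3,8-trimethoxy-6-(trifluoromethylsulfonyloxy)-10,11-dihydro-5H-dibenzo[a,d][7]annulen-5-yl]acetate (C8 R; C9 S; H8 and H9 cis)
Conditions: H2 (4 bar), Pd/C (10 %), EtOAc, 25 °C
Reagents that add atoms: none
Why: Heterogeneous syn-hydrogenation of a β,β-diaryl acrylate, in which ring C on C9 (kept pseudo-axial by peri strain with b5–H) shields one face so that hydrogen should arrive anti to it and place H8 cis to H9 (C8 R), the same 1,4-cis outcome known for 4-aryl-1-tetralone imines and 1-alkylidene tetralins; the base-free medium spares the aryl triflate.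

Step 12
Reactants: 16 triflate ester; 17 3,5-dimethylisoxazole
Product: 20 methyl 2-[(5R,11S)-11-(3,4-dimethoxyphenyl)-2,3,8-trimethoxy-6-[(3-methylisoxazol-5-yl)methyl]-10,11-dihydro-5H-dibenzo[a,d][7]annulen-5-yl]acetate, via 5-(lithiomethyl)-3-methylisoxazole 18 (not isolated), via (3-methylisoxazol-5-yl)methylzinc chloride 19 (not isolated)
Conditions: 17 (2 equiv), n-BuLi (2 equiv), THF, −78 °C; ZnCl2 (2.2 equiv), −78 → 0 °C; then 16, Pd(OAc)2 (5 mol %), SPhos (10 mol %), THF, 60 °C
Reagents that add atoms: none
Why: Lateral lithiation of 3,5-dimethylisoxazole takes place at the C5 methyl group, transmetalation to zinc makes the carbanion compatible with the ester, and Negishi coupling of heterobenzylic zinc reagents with a bulky biarylphosphine copes with the ortho-substituted aryl triflate.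

Step 13
Reactants: 20 isoxazole
Product: 22 methyl 2-[(5R,11S)-11-(3,4-dimethoxyphenyl)-6-(2,4-dioxopentyl)-2,3,8-trimethoxy-10,11-dihydro-5H-dibenzo[a,d][7]annulen-5-yl]acetate (seco-ring A diketo ester), via enaminone 21 (not isolated)
Conditions: H2 (1 bar), Pd/C (10 %), EtOH, 25 °C; filter; 1 M aq HCl, THF, 25 °C
Reagents that add atoms: water, O
Why: Hydrogenolysis of the weak isoxazole N–O bond gives the vinylogous amide, and mild aqueous acid hydrolyses it to the β-diketone, with nothing else in the molecule being reducible or acid-labile.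

Step 14
Reactants: 22 diketo ester
Product: 24 ring A resorcinol pentamethyl ether with the full target skeleton (C8 R; C9 S), via cyclic triketone 23 (not isolated)
Conditions: LiN(SiMe3)2 (2.5 equiv), THF, −78 → 25 °C; then degassed 2 M aq KOH, MeOH, 25 → 40 °C; then 1 M HCl to pH 3
Reagents that add atoms: none
Why: The first equivalent of base converts the diketone into its a2 enolate, which switches off both ketones as electrophiles (so the C7 ester enolate cannot add to a3), and the second removes a benzylic a4 proton, more acidic than the C7 ester protons, to give a 1,3-dianion that reacts at its less delocalised a4 terminus. a4 adds to ester carbon a5 and methoxide leaves, a 6-(enolexo)-exo-trig Claisen closure of the carbocycle a4–a5–C7–C8–d6–d5, made irreversible by deprotonation of the very acidic a4–H of triketone 23. In aqueous KOH the a1 enolate extended to methyl a6 adds to the a5 ketone, a 6-(enolendo)-exo-trig aldol closure of ring A, and loss of water with enolisation of a1 and a3 gives the resorcinol as the thermodynamic sink. The closest known reaction types are the terminal acylation of β-diketone dianions by esters to 1,3,5-triketones and the alkali-induced cyclisation of such triketones to resorcinols. No stereocentre is created, and C8 and C9 carry no acidifying neighbour, so both are conserved. The selectivity needed is a4 over a2 and a6 in the acylation (secured by ring size, since those carbons would have to close eight- and ten-membered rings), a6-to-a5 over C7-to-a1 in the aldol (the latter gives a bridged bicycle that cannot aromatise and reverts), and C- over O-cyclisation (secured by staying basic until ring A is aromatic, which excludes 4-pyranone formation).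

Step 15
Reactants: 24 pentamethyl ether
Product: 25 CNP0306974.1 (heptaphenol; C8 R; C9 S)
Conditions: BBr3 (12 equiv), CH2Cl2, −78 → 25 °C; then ice–H2O
Reagents that add atoms: none
Why: Lewis-acid cleavage of aryl methyl ethers with BBr3 removes all five methyl groups (the excess covers the two free phenols), and no epimerisable or acid-labile site is left in the all-carbon framework.

## Compound list

1 | 3',4'-dimethoxyacetophenone | CC(=O)c1ccc(OC)c(OC)c1 | starting material
2 | 1-bromo-3,5-dimethoxybenzene | COc1cc(Br)cc(OC)c1 | starting material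
3 | 1-(3,4-dimethoxyphenyl)-2-(3,5-dimethoxyphenyl)ethan-1-one | COc1cc(CC(=O)c2ccc(OC)c(OC)c2)cc(OC)c1 | intermediate
4 | (Z)-1-(3,4-dimethoxyphenyl)-2-(3,5-dimethoxyphenyl)ethenyl 4-methylbenzenesulfonate | COc1ccc(cc1OC)/C(OS(=O)(=O)c1ccc(C)cc1)=C/c1cc(OC)cc(OC)c1 | intermediate
5 | methyl 2-bromo-4,5-dimethoxybenzoate | COC(=O)c1cc(OC)c(OC)cc1Br | starting material
6 | methyl 4,5-dimethoxy-2-(4,4,5,5-tetramethyl-1,3,2-dioxaborolan-2-yl)benzoate | COC(=O)c1cc(OC)c(OC)cc1B1OC(C)(C)C(C)(C)O1 | intermediate
7 | methyl 2-[(Z)-1-(3,4-dimethoxyphenyl)-2-(3,5-dimethoxyphenyl)ethenyl]-4,5-dimethoxybenzoate | COC(=O)c1cc(OC)c(OC)cc1/C(c1ccc(OC)c(OC)c1)=C\c1cc(OC)cc(OC)c1 | intermediate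
8 | methyl 2-[(1S)-1-(3,4-dimethoxyphenyl)-2-(3,5-dimethoxyphenyl)ethyl]-4,5-dimethoxybenzoate | COC(=O)c1cc(OC)c(OC)cc1[C@H](c1ccc(OC)c(OC)c1)Cc1cc(OC)cc(OC)c1 | intermediate
9 | 2-[(1S)-1-(3,4-dimethoxyphenyl)-2-(3,5-dimethoxyphenyl)ethyl]-4,5-dimethoxybenzoic acid | OC(=O)c1cc(OC)c(OC)cc1[C@H](c1ccc(OC)c(OC)c1)Cc1cc(OC)cc(OC)c1 | intermediate
10 | mixed anhydride of 9 and trifluoroacetic acid | O=C(OC(=O)C(F)(F)F)c1cc(OC)c(OC)cc1[C@H](c1ccc(OC)c(OC)c1)Cc1cc(OC)cc(OC)c1 | intermediate
11 | (11S)-11-(3,4-dimethoxyphenyl)-2,3,6,8-tetramethoxy-10,11-dihydro-5H-dibenzo[a,d][7]annulen-5-one | O=C1c2cc(OC)c(OC)cc2[C@H](c2ccc(OC)c(OC)c2)Cc2cc(OC)cc(OC)c21 | intermediate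
12 | (11S)-11-(3,4-dimethoxyphenyl)-6-hydroxy-2,3,8-trimethoxy-10,11-dihydro-5H-dibenzo[a,d][7]annulen-5-one | O=C1c2cc(OC)c(OC)cc2[C@H](c2ccc(OC)c(OC)c2)Cc2cc(OC)cc(O)c21 | intermediate
13 | 6-triflate of 12 | O=C1c2cc(OC)c(OC)cc2[C@H](c2ccc(OC)c(OC)c2)Cc2cc(OC)cc(OS(=O)(=O)C(F)(F)F)c21 | intermediate
14 | β-hydroxy ester, Reformatsky adduct of 13 (C8 carbinol configuration undefined) | COC(=O)CC1(O)c2cc(OC)c(OC)cc2[C@H](c2ccc(OC)c(OC)c2)Cc2cc(OC)cc(OS(=O)(=O)C(F)(F)F)c21 | intermediate
15 | methyl (2E)-5-ylidene acetate of the triflate (ester cis to ring B) | COC(=O)/C=C1\c2cc(OC)c(OC)cc2[C@H](c2ccc(OC)c(OC)c2)Cc2cc(OC)cc(OS(=O)(=O)C(F)(F)F)c21 | intermediate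
16 | methyl 2-[(5R,11S)-11-(3,4-dimethoxyphenyl)-2,3,8-trimethoxy-6-(trifluoromethylsulfonyloxy)-10,11-dihydro-5H-dibenzo[a,d][7]annulen-5-yl]acetate | COC(=O)C[C@@H]1c2cc(OC)c(OC)cc2[C@H](c2ccc(OC)c(OC)c2)Cc2cc(OC)cc(OS(=O)(=O)C(F)(F)F)c21 | intermediate
17 | 3,5-dimethylisoxazole | Cc1cc(C)on1 | starting material
18 | 5-(lithiomethyl)-3-methylisoxazole | [Li]Cc1cc(C)no1 | intermediate
19 | (3-methylisoxazol-5-yl)methylzinc chloride | Cl[Zn]Cc1cc(C)no1 | intermediate
20 | methyl 2-[(5R,11S)-11-(3,4-dimethoxyphenyl)-2,3,8-trimethoxy-6-[(3-methylisoxazol-5-yl)methyl]-10,11-dihydro-5H-dibenzo[a,d][7]annulen-5-yl]acetate | COC(=O)C[C@@H]1c2cc(OC)c(OC)cc2[C@H](c2ccc(OC)c(OC)c2)Cc2cc(OC)cc(Cc3cc(C)no3)c21 | intermediate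
21 | enaminone, 6-[(3Z)-4-amino-2-oxopent-3-en-1-yl] analogue of 20 | COC(=O)C[C@@H]1c2cc(OC)c(OC)cc2[C@H](c2ccc(OC)c(OC)c2)Cc2cc(OC)cc(CC(=O)/C=C(/C)N)c21 | intermediate
22 | seco-ring A diketo ester, 6-(2,4-dioxopentyl) compound, pentamethyl ether | COC(=O)C[C@@H]1c2cc(OC)c(OC)cc2[C@H](c2ccc(OC)c(OC)c2)Cc2cc(OC)cc(CC(=O)CC(C)=O)c21 | intermediate
23 | cyclic triketone after a4–a5 closure (drawn as triketo tautomer; a4 undefined) | CC(=O)CC(=O)C1C(=O)C[C@@H]2c3cc(OC)c(OC)cc3[C@H](c3ccc(OC)c(OC)c3)Cc3cc(OC)cc1c32 | intermediate
24 | target skeleton with free ring A resorcinol, pentamethyl ether | Oc1cc(O)c2c(c1)C[C@@H]1c3cc(OC)c(OC)cc3[C@H](c3ccc(OC)c(OC)c3)Cc3cc(OC)cc-2c31 | intermediate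
25 | CNP0306974.1 | Oc1cc(O)c2c(c1)C[C@@H]1c3cc(O)c(O)cc3[C@H](c3ccc(O)c(O)c3)Cc3cc(O)cc-2c31 | target

Total step count: 15. Longest linear sequence: 14 (steps 1, 2 and 4–15; step 3 is a one-step side branch).

## Steps most likely to fail

**1. Step 14.**
- What may go wrong: enolisation of the ester may stall the Claisen closure. Hydroxide would then saponify whatever ester is left. Retro-Claisen cleavage of the triketone may also outrun the aldol closure.
- Fallback: the two closures are taken apart. It sets out from 16 and bypasses steps 12 and 13. Palladium-catalysed mono-α-arylation of acetone ([Pd(cinnamyl)Cl]2, Mor-DalPhos, Cs2CO3, acetone, 90 °C) should give the arylacetone F1. KOtBu in THF then closes the carbocycle by intramolecular Claisen acylation of the benzylic ketone enolate a4, giving the cyclic β-diketone F2. Its dianion (LiN(iPr)2, 2.2 equiv, THF, −78 → 0 °C) forms at the acetyl methyl a2, as with 2-acetylcyclohexanone. Acylation of this dianion with N-methoxy-N-methylacetamide comes back to the route at triketone 23, which is aromatised with aqueous KOH to 24 as in the second half of step 14.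

**2. Step 5.**
- What may go wrong: turnover may be slow at the crowded alkene. Iridium hydride may cause partial Z-to-E isomerisation. Enantioface discrimination between two similar geminal aryl groups may be weak.
- Fallback: asymmetric catalysis is replaced by resolution. It sets out from 7. Hydrogenation over Pd/C in EtOAc gives the racemic triarylethane ester F3. This is separated by preparative chromatography on a chiral stationary phase, and the S enantiomer is 8, where the route is rejoined.

**3. Step 11.**
- What may go wrong: the facial selectivity at the exocyclic alkene may be poor if the conformer with ring C pseudo-equatorial reacts. Slow reduction may also allow hydrogenolysis of the aryl C–O bond of the triflate.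
- Fallback: reagent control on a lactone replaces substrate control. It sets out from 12 and bypasses steps 9 and 10 as well. (Triphenylphosphoranylidene)ketene, Ph3P=C=C=O, in toluene at 110 °C acylates the phenol and closes by intramolecular Wittig olefination to the bridged 4-arylcoumarin F4. Copper hydride conjugate reduction follows (Cu(OAc)2·H2O, DTBM-SEGPHOS in the antipode that delivers hydride anti to ring C, (EtO)2MeSiH, t-BuOH, toluene) and gives the dihydrocoumarin F5. NaOMe in MeOH at 0 °C with an AcOH quench opens it to the phenol methyl ester F6. Tf2O with pyridine then returns to the route at 16.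

## Further compounds

F1 | step 14 | arylacetone, 6-(2-oxopropyl) analogue of 16 | COC(=O)C[C@@H]1c2cc(OC)c(OC)cc2[C@H](c2ccc(OC)c(OC)c2)Cc2cc(OC)cc(CC(C)=O)c21
F2 | step 14 | cyclic β-diketone, 1-acetyl-2-tetralone fused to the dibenzosuberane (a4 undefined) | CC(=O)C1C(=O)C[C@@H]2c3cc(OC)c(OC)cc3[C@H](c3ccc(OC)c(OC)c3)Cc3cc(OC)cc1c32
F3 | step 5 | racemic methyl 2-[1-(3,4-dimethoxyphenyl)-2-(3,5-dimethoxyphenyl)ethyl]-4,5-dimethoxybenzoate | COC(=O)c1cc(OC)c(OC)cc1C(c1ccc(OC)c(OC)c1)Cc1cc(OC)cc(OC)c1
F4 | step 11 | bridged 4-arylcoumarin (lactone O on d5; C7=C8) | O=C1Oc2cc(OC)cc3c2C(=C1)c1cc(OC)c(OC)cc1[C@H](c1ccc(OC)c(OC)c1)C3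
F5 | step 11 | dihydrocoumarin (C8 R; C9 S) | O=C1C[C@@H]2c3cc(OC)c(OC)cc3[C@H](c3ccc(OC)c(OC)c3)Cc3cc(OC)cc(O1)c32
F6 | step 11 | phenol methyl ester, 6-hydroxy analogue of 16 | COC(=O)C[C@@H]1c2cc(OC)c(OC)cc2[C@H](c2ccc(OC)c(OC)c2)Cc2cc(OC)cc(O)c21
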